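## Retrosynthetic overview

1. Final C–O change: the ring C–OOH is a vinylogous peroxy acid. It is traced back to cochliodinol by mono-triflation of one of the two equivalent ring C–OH groups, followed by perhydrolysis.
2. Key disconnection: cochliodinol is cut at the two ring bonds that join an indolyl-bearing carbon to a ring C=O carbon. This gives two molecules of 3-(5-prenylindol-3-yl)pyruvic acid. In the forward sense the step is a magnesium-templated, head-to-tail double Claisen cyclodimerisation of the acyl imidazolide.
3. Enabling feature: the six quinone-ring carbons are two identical C3 units (indolyl-C, C–O, C=O) joined head to tail. Each indolyl-bearing carbon lies between two oxygenated ring carbons (a 1,3-dicarbonyl relation). 2,5-Dihydroxy-1,4-benzoquinone is a tautomer of cyclohexane-1,2,4,5-tetraone, which is exactly the oxidation level of two arylpyruvoyl units.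
4. Monomer: the pyruvic acid comes from 5-prenylindole-3-carbaldehyde (Erlenmeyer–Plöchl azlactone, then hydrolysis), the aldehyde from a Vilsmeier–Haack formylation, and 5-prenylindole from a Stille coupling of 5-bromoindole.
5. Ring order: both indole bicycles are bought intact. The quinone ring is the only ring formed, and it forms in the key step.

Key step: step 5

Assumption: the target has no stereocentre and no configurable alkene. The enolisable pyruvoyl compounds are written as keto tautomers although they should be largely enolic. Prenyl means 3-methylbut-2-en-1-yl.

## Route

Step 1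
Reactants: 1 5-bromo-1H-indole; 2 tributyl(3-methylbut-2-en-1-yl)stannane
Product: 3 5-prenyl-1H-indole
Conditions: Pd(PPh3)4 (5 mol %), DMF, 100 °C, argon
Reagents that add atoms: none
Why: Stille coupling, in which oxidative addition of the aryl bromide to zerovalent palladium, prenyl transfer from tin and reductive elimination at the unsubstituted allyl terminus should give the linear prenyl arene, and the neutral medium tolerates the free indole NH.

Step 2
Reactants: 3 5-prenyl-1H-indole
Product: 5 5-prenyl-1H-indole-3-carbaldehyde, via Vilsmeier iminium chloride 4 (not isolated)
Conditions: POCl3 (1.1 equiv), DMF, 0 °C to rt; then aq. NaOH, 0 to 60 °C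
Reagents that add atoms: N,N-dimethylformamide CN(C)C=O; water O
Why: Vilsmeier–Haack formylation, in which the chloroiminium salt attacks indole C3 far faster than the trisubstituted alkene and aqueous base hydrolyses iminium salt 4 to the aldehyde.

Step 3
Reactants: 5 5-prenyl-1H-indole-3-carbaldehyde; 6 N-acetylglycine
Product: 7 (Z)-4-[(1-acetyl-5-prenylindol-3-yl)methylidene]-2-methyl-1,3-oxazol-5(4H)-one
Conditions: NaOAc (1 equiv), Ac2O, 100 °C
Reagents that add atoms: acetic anhydride CC(=O)OC(C)=O
Why: Erlenmeyer–Plöchl azlactone synthesis, classical for indole-3-carbaldehydes, in which concurrent N-acetylation lifts the vinylogous-amide deactivation of the aldehyde and the thermodynamically preferred Z-alkylidene azlactone (indolyl cis to the ring nitrogen) should form, a geometry that is erased in the next step.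

Step 4
Reactants: 7 (Z)-azlactone
Product: 8 3-(5-prenyl-1H-indol-3-yl)-2-oxopropanoic acid
Conditions: aq. NaOH (2 M), reflux, argon; then cold 2 M HCl to pH 2
Reagents that add atoms: water O
Why: Alkaline azlactone hydrolysis, the classical route to arylpyruvic acids, in which hydroxide opens the lactone, removes the indole N-acetyl group and cleaves the enamide to ammonia, acetate and the keto acid, while the prenyl group is inert to base and air is excluded because the enolate autoxidises.

Step 5
Reactants: 8 3-(5-prenyl-1H-indol-3-yl)-2-oxopropanoic acid (two molecules)
Product: 11 cochliodinol [2,5-dihydroxy-3,6-bis(5-prenyl-1H-indol-3-yl)-1,4-benzoquinone], via acyl imidazolide 9 (not isolated), via open-chain C-acylated dimer 10 (not isolated)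
Conditions: 1,1'-carbonyldiimidazole (1.0 equiv per acid), THF, 0 °C to rt; then MgCl2 (1.5 equiv), Et3N (4 equiv), THF–MeCN, 0 to 45 °C, argon; cold 10 % aq. citric acid work-up
Reagents that add atoms: none
Why: Proposed new method: carbonyldiimidazole turns each acid into acyl imidazolide 9, and MgCl2/Et3N soft enolisation then lets the indolyl-bearing carbon of one molecule (held as a five-membered O,O-magnesium chelate) attack the imidazolide carbonyl of a second molecule to give 10, whose remaining indolyl-CH2 carbon attacks the remaining imidazolide carbonyl, so both ring C–C bonds form head to tail in one flask and the resulting cyclohexane-1,2,4,5-tetraone simply tautomerises to the dihydroxyquinone with no redox step. The closest known reaction types are the Masamune–Brooks acylation of magnesium enolates by acyl imidazolides, the MgCl2/Et3N C-acylation of activated carbonyl compounds, the base-induced Dieckmann-type isomerisation of 3-hydroxy-4-aryl-6-arylidenepyran-2,5-diones to 2,5-dihydroxy-3,6-diarylbenzoquinones and the enzymatic dimerisation of arylpyruvoyl thioesters; what is new is running two such Claisen events as a non-enzymatic cyclodimerisation of an arylpyruvic acid. The only ring closed is the central six-membered carbocycle, by a 6-(enolendo)-exo-trig Dieckmann acylation that should outrun chain growth because it is intramolecular. No stereocentre is created. The step needs Claisen over aldol and C- over O-acylation: the first is secured because the (indol-3-yl)pyruvoyl unit is fully enolised (its C=C is conjugated with the electron-rich indole), so no free ketone carbonyl is on offer and the imidazolide carbon is the only electrophile, and the second because enol esters or enol lactones from O-acylation remain active esters that the liberated imidazole reopens, whereas each C-acylation is locked as the magnesium chelate of a strongly acidic tricarbonyl. Head-to-tail regiochemistry is automatic, since each monomer holds one nucleophilic carbon and one acyl carbon two bonds apart.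

Step 6
Reactants: 11 cochliodinol
Product: 12 cochliodinol mono-triflate [4-hydroxy-3,6-dioxo-2,5-bis(5-prenyl-1H-indol-3-yl)cyclohexa-1,4-dien-1-yl trifluoromethanesulfonate]
Conditions: 2,6-lutidine (1.1 equiv), Tf2O (1.0 equiv, slow addition), CH2Cl2, −78 °C
Reagents that add atoms: trifluoromethanesulfonic anhydride O=S(=O)(OS(=O)(=O)C(F)(F)F)C(F)(F)F
Why: O-sulfonylation of a vinylogous acid (hydroxyquinone to quinonyl triflate, a known conversion of 2-hydroxy-1,4-quinones), in which one equivalent of anhydride added slowly to the mono-lutidinium salt at low temperature should stop mainly at mono-activation, the indole NH being non-nucleophilic without deprotonation.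

Step 7
Reactants: 12 cochliodinol mono-triflate
Product: 13 hydroperoxycochliodinol
Conditions: anhydrous H2O2 in Et2O (5 equiv), 2,6-lutidine (2.2 equiv), THF, −40 to −10 °C, dark, argon; cold pH 4 phosphate buffer work-up
Reagents that add atoms: hydrogen peroxide OO
Why: Proposed new method: perhydrolysis of a vinylogous triflic anhydride, in which the alpha-effect nucleophile H2O2 (or its anion) adds to the OTf-bearing ring carbon of the enone half C(OTf)=C(indolyl)–C=O and the resulting enolate should expel triflate far faster than it could displace hydroxide from the O–O bond (the Weitz–Scheffer epoxidation path), the hydroxyquinone half being an electronically separate oxonol anion joined only through two ring C–C single bonds; the closest known reaction types are the preparation of peroxy acids from acyl chlorides or acyl imidazolides with H2O2 and the hydroxide displacement of halide in 2,5-dihalo-3,6-bis(indolyl)benzoquinones.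

## Compound list

1 | 5-bromo-1H-indole | Brc1ccc2[nH]ccc2c1 | starting material
2 | tributyl(3-methylbut-2-en-1-yl)stannane | CCCC[Sn](CCCC)(CCCC)CC=C(C)C | starting material
3 | 5-prenyl-1H-indole | CC(C)=CCc1ccc2[nH]ccc2c1 | intermediate
4 | N,N-dimethyl-1-(5-prenyl-1H-indol-3-yl)methaniminium chloride | C[N+](C)=Cc1c[nH]c2ccc(CC=C(C)C)cc12.[Cl-] | intermediate
5 | 5-prenyl-1H-indole-3-carbaldehyde | O=Cc1c[nH]c2ccc(CC=C(C)C)cc12 | intermediate
6 | N-acetylglycine | CC(=O)NCC(=O)O | starting material
7 | (Z)-4-[(1-acetyl-5-prenylindol-3-yl)methylidene]-2-methyl-1,3-oxazol-5(4H)-one | CC1=N/C(=C\c2cn(C(C)=O)c3ccc(CC=C(C)C)cc23)C(=O)O1 | intermediate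
8 | 3-(5-prenyl-1H-indol-3-yl)-2-oxopropanoic acid (keto tautomer drawn) | O=C(O)C(=O)Cc1c[nH]c2ccc(CC=C(C)C)cc12 | intermediate
9 | 1-(imidazol-1-yl)-3-(5-prenyl-1H-indol-3-yl)propane-1,2-dione (keto tautomer drawn) | O=C(Cc1c[nH]c2ccc(CC=C(C)C)cc12)C(=O)n1ccnc1 | intermediate
10 | 1-(imidazol-1-yl)-3,6-bis(5-prenyl-1H-indol-3-yl)hexane-1,2,4,5-tetraone (keto tautomer drawn; the C3–H centre is labile and enolised under the conditions) | O=C(Cc1c[nH]c2ccc(CC=C(C)C)cc12)C(=O)C(c1c[nH]c2ccc(CC=C(C)C)cc12)C(=O)C(=O)n1ccnc1 | intermediate
11 | cochliodinol | CC(C)=CCc1ccc2[nH]cc(C3=C(O)C(=O)C(c4c[nH]c5ccc(CC=C(C)C)cc45)=C(O)C3=O)c2c1 | intermediate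
12 | cochliodinol mono-triflate | CC(C)=CCc1ccc2[nH]cc(C3=C(O)C(=O)C(c4c[nH]c5ccc(CC=C(C)C)cc45)=C(OS(=O)(=O)C(F)(F)F)C3=O)c2c1 | intermediate
13 | hydroperoxycochliodinol | CC(C)=CCc1ccc2[nH]cc(C3=C(O)C(=O)C(c4c[nH]c5ccc(CC=C(C)C)cc45)=C(OO)C3=O)c2c1 | target

## Counts and risks

Total step count: 7. Longest linear sequence: 7 (fully linear; step 5 consumes two molecules of the same monomer).

**1. Step 5.**
- What may go wrong: O-acylation and chain growth to oligomeric enol esters may outrun C-acylation. The activated keto acid may lose its enol masking and drift into aldol-type self-condensation. The enolate may also autoxidise.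
- Fallback: it uses known chemistry and a different disconnection, in which the quinone ring is bought and the indoles are attached to it. It sets out from 3 and comes back at 11.
- Two equivalents of 3 are condensed with bromanil (2,3,5,6-tetrabromo-1,4-benzoquinone) under Cs2CO3 in MeCN at room temperature.
- Addition–elimination through indole C3 should give 2,5-dibromo-3,6-bis(5-prenyl-1H-indol-3-yl)-1,4-benzoquinone F1.
- NaOH in aqueous MeOH at reflux, followed by acidification, replaces both bromides by hydroxyl and delivers 11.

**2. Step 7.**
- What may go wrong: the peroxide adduct may close to an epoxide. Attack at sulfur may return the hydroxyquinone. The product hydroperoxide may couple with a second triflate. Oxygen may transfer from the product to the prenyl or indole units in the basic medium.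
- Fallback: it uses a monoprotected hydrogen peroxide in place of free H2O2. It sets out from 12 and comes back at 13.
- 2-Methoxyprop-2-yl hydroperoxide F2 is prepared by ozonolysis of 2,3-dimethylbut-2-ene in methanol.
- Its caesium salt (Cs2CO3, DMF, 0 °C) displaces the triflate by addition–elimination and should give the cochliodinol 2-methoxyprop-2-yl peroxyketal F3. F2 has only one nucleophilic oxygen and F3 has no free O–O–H, so neither dimeric peroxide formation nor oxygen transfer is possible at this stage.
- AcOH–THF–H2O at room temperature then hydrolyses the ketal to 13.
- The use of this monoperoxyketal as a hydroperoxide-anion equivalent, its mild acid unmasking, and the substitution of activated quinones by oxygen nucleophiles are all known operations.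

**3. Step 6.**
- What may go wrong: mono-selectivity may be lost through over-triflation, and the product may hydrolyse during isolation.
- Fallback: it replaces statistical control by kinetic control. It sets out from 11 and comes back at 12.
- Exhaustive triflation (Tf2O 2.5 equiv, 2,6-lutidine, CH2Cl2, −78 to 0 °C) should give cochliodinol bis-triflate F4.
- LiOH (2.0 equiv, THF–H2O, −20 °C) then removes a single triflate. The quinonolate anion formed by the first substitution repels further hydroxide. Cleavage at carbon and cleavage at sulfur both lead to the same product, 12.

## Further compounds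

F1 | step 5 | 2,5-dibromo-3,6-bis(5-prenyl-1H-indol-3-yl)-1,4-benzoquinone | CC(C)=CCc1ccc2[nH]cc(C3=C(Br)C(=O)C(c4c[nH]c5ccc(CC=C(C)C)cc45)=C(Br)C3=O)c2c1
F2 | step 7 | 2-methoxyprop-2-yl hydroperoxide | COC(C)(C)OO
F3 | step 7 | cochliodinol 2-methoxyprop-2-yl peroxyketal | CC(C)=CCc1ccc2[nH]cc(C3=C(O)C(=O)C(c4c[nH]c5ccc(CC=C(C)C)cc45)=C(OOC(C)(C)OC)C3=O)c2c1
F4 | step 6 | cochliodinol bis-triflate | CC(C)=CCc1ccc2[nH]cc(C3=C(OS(=O)(=O)C(F)(F)F)C(=O)C(c4c[nH]c5ccc(CC=C(C)C)cc45)=C(OS(=O)(=O)C(F)(F)F)C3=O)c2c1
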